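**Retrosynthetic overview**
- The target is the phenol-deprotected tiglate of an (S)-prenyl carbinol; the ester C–O bond and the prenyl alkene (cross-metathesis with 2-methyl-2-butene) are disconnected first.
- Key C–C disconnection: the carbinol carbon to its CH2 neighbour, made by Brown asymmetric carbonyl allylation of a 2-arylacrolein with an allylborane; this sets the only stereocentre (S).
- The 2-arylacrolein comes from Mannich α-methylenation of an arylacetaldehyde, itself from oxidative cleavage of an ortho-allyl phenol made by aromatic Claisen rearrangement.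
- The phenol comes from 2,6-dimethoxytoluene by Vilsmeier formylation and Dakin oxidation.
- No ring is formed; the benzene ring is bought and only substituted.

Assumption: reagents that only deliver atoms are bought, named with SMILES and carry no number; TBS = tert-butyldimethylsilyl, Ipc = isopinocampheyl.

**Step 1**
Reactants: 1 2,6-dimethoxytoluene
Product: 3 2,4-dimethoxy-3-methylbenzaldehyde, via aryl iminium salt 2 (not isolated)
Conditions: POCl3 (1.5 equiv), DMF, 0 °C → 85 °C, 5 h; then ice/H2O, aq NaOH to pH 7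
Reagents that add atoms: N,N-dimethylformamide, CN(C)C=O (formyl carbon); water, O (carbonyl oxygen)
Why: Vilsmeier–Haack formylation attacks the two equivalent positions ortho/para to the methoxy groups, so one aldehyde forms and no stereocentre is involved.

**Step 2**
Reactants: 3 2,4-dimethoxy-3-methylbenzaldehyde
Product: 5 2,4-dimethoxy-3-methylphenol, via aryl formate 4 (not isolated)
Conditions: mCPBA (1.3 equiv), CH2Cl2, 0 °C → rt; then K2CO3 (0.2 equiv), degassed MeOH, rt
Reagents that add atoms: mCPBA, OOC(=O)c1cccc(Cl)c1 (inserted oxygen)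
Why: Dakin-type Baeyer–Villiger oxidation, in which the electron-rich aryl group migrates to oxygen and the resulting formate is methanolysed.

**Step 3**
Reactants: 5 2,4-dimethoxy-3-methylphenol
Product: 6 1-(allyloxy)-2,4-dimethoxy-3-methylbenzene
Conditions: allyl bromide (1.2 equiv), K2CO3 (2 equiv), acetone, reflux
Reagents that add atoms: allyl bromide, C=CCBr
Why: Williamson ether synthesis of a phenoxide with a reactive primary allylic bromide.

**Step 4**
Reactants: 6 1-(allyloxy)-2,4-dimethoxy-3-methylbenzene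
Product: 8 6-allyl-2,4-dimethoxy-3-methylphenol, via ortho-dienone 7 (not isolated)
Conditions: PhNEt2, 195 °C, sealed tube, 8 h
Reagents that add atoms: none
Why: Aromatic Claisen rearrangement ([3,3]-sigmatropic) can only end at the single unsubstituted ortho carbon (the other ortho and the para position carry substituents), then tautomerises to the phenol.

**Step 5**
Reactants: 8 6-allyl-2,4-dimethoxy-3-methylphenol
Product: 9 (2-allyl-4,6-dimethoxy-5-methylphenoxy)(tert-butyl)dimethylsilane
Conditions: TBSCl (1.3 equiv), imidazole (2.5 equiv), DMF, rt → 40 °C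
Reagents that add atoms: tert-butyldimethylsilyl chloride, CC(C)(C)[Si](C)(C)Cl
Why: Imidazole-promoted silylation masks the phenol as a fluoride-labile aryl silyl ether that survives the oxidative, borane and metathesis steps.

**Step 6**
Reactants: 9 (2-allyl-4,6-dimethoxy-5-methylphenoxy)(tert-butyl)dimethylsilane
Product: 11 2-[2-(tert-butyldimethylsilyloxy)-3,5-dimethoxy-4-methylphenyl]acetaldehyde, via vicinal diol 10 (not isolated)
Conditions: OsO4 (2 mol %), NaIO4 (4 equiv), 2,6-lutidine (2 equiv), dioxane/H2O 3:1, rt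
Reagents that add atoms: osmium tetroxide OsO4, O=[Os](=O)(=O)=O (delivers the oxygen, catalytic); sodium periodate NaIO4, [Na+].[O-]I(=O)(=O)=O (terminal oxidant that turns OsO4 over, with water, O)
Why: Lemieux–Johnson oxidation dihydroxylates the only alkene and cleaves the diol in the same flask, with 2,6-lutidine suppressing over-oxidation.

**Step 7**
Reactants: 11 2-[2-(tert-butyldimethylsilyloxy)-3,5-dimethoxy-4-methylphenyl]acetaldehyde
Product: 13 2-[2-(tert-butyldimethylsilyloxy)-3,5-dimethoxy-4-methylphenyl]prop-2-enal, via Mannich base 12 (not isolated)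
Conditions: (CH2=NMe2)I (1.5 equiv), Et3N (3 equiv), CH2Cl2, rt, 12 h; short silica plug, used at once
Reagents that add atoms: dimethylmethylideneammonium iodide (Eschenmoser's salt), C=[N+](C)C.[I-]
Why: Mannich reaction of the benzylic enol with the preformed iminium ion, followed by E1cB loss of dimethylamine, gives the α-methylene aldehyde, which has no α-hydrogen left.

**Step 8** (key step)
Reactants: 13 2-[2-(tert-butyldimethylsilyloxy)-3,5-dimethoxy-4-methylphenyl]prop-2-enal
Product: 15 (3S)-2-[2-(tert-butyldimethylsilyloxy)-3,5-dimethoxy-4-methylphenyl]hexa-1,5-dien-3-ol, via borinate ester 14 (not isolated)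
Conditions: (−)-Ipc2BOMe (1.5 equiv), CH2=CHCH2MgBr (1.4 equiv), Et2O, 0 °C → rt, 1 h; then 13, −78 °C, 3 h; then H2NCH2CH2OH, rt
Reagents that add atoms: allylmagnesium bromide, C=CC[Mg]Br (allyl group, passed on through (−)-B-allyldiisopinocampheylborane); (−)-B-methoxydiisopinocampheylborane, COB([C@@H]1C[C@@H]2C[C@H]([C@H]1C)C2(C)C)[C@@H]1C[C@@H]2C[C@H]([C@H]1C)C2(C)C (Ipc2B unit, kept only in 14)
Why: Brown asymmetric allylboration through a closed chair transition state; the reagent derived from (+)-α-pinene delivers allyl to the Si face of the aldehyde (the sense that gives (S)-1-phenylbut-3-en-1-ol from PhCHO), setting the (S)-carbinol, to be confirmed by Mosher ester analysis.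

**Step 9**
Reactants: 15 (3S)-2-[2-(tert-butyldimethylsilyloxy)-3,5-dimethoxy-4-methylphenyl]hexa-1,5-dien-3-ol
Product: 16 (3S)-2-[2-(tert-butyldimethylsilyloxy)-3,5-dimethoxy-4-methylphenyl]-6-methylhepta-1,5-dien-3-ol
Conditions: 2-methyl-2-butene/CH2Cl2 1:1, second-generation Grubbs catalyst (H2IMes)(PCy3)Cl2Ru=CHPh (5 mol %), 40 °C, sealed tube
Reagents that add atoms: 2-methyl-2-butene, CC=C(C)C (isopropylidene unit)
Why: Olefin cross-metathesis engages only the monosubstituted terminal alkene, because the hindered 1,1-disubstituted aryl alkene is inert and ring closure would need a cyclobutene; the stereocentre is untouched.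

**Step 10**
Reactants: 16 (3S)-2-[2-(tert-butyldimethylsilyloxy)-3,5-dimethoxy-4-methylphenyl]-6-methylhepta-1,5-dien-3-ol
Product: 17 (3S)-2-[2-(tert-butyldimethylsilyloxy)-3,5-dimethoxy-4-methylphenyl]-6-methylhepta-1,5-dien-3-yl (2E)-2-methylbut-2-enoate
Conditions: tigloyl chloride (2 equiv), pyridine (4 equiv), DMAP (0.2 equiv), CH2Cl2, 0 °C → rt
Reagents that add atoms: tigloyl chloride ((2E)-2-methylbut-2-enoyl chloride), C/C=C(\C)C(=O)Cl
Why: DMAP-catalysed acylation with pyridine as base (no vinylketene deconjugation) forms the ester at oxygen, so the C–O stereocentre and the (E)-geometry are retained.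

**Step 11**
Reactants: 17 (3S)-2-[2-(tert-butyldimethylsilyloxy)-3,5-dimethoxy-4-methylphenyl]-6-methylhepta-1,5-dien-3-yl (2E)-2-methylbut-2-enoate
Product: 18 (3S)-2-(2-hydroxy-3,5-dimethoxy-4-methylphenyl)-6-methylhepta-1,5-dien-3-yl (2E)-2-methylbut-2-enoate
Conditions: Bu4NF (1.2 equiv), AcOH (1.5 equiv), THF, 0 °C, 30 min
Reagents that add atoms: none
Why: Fluoride-driven Si–O cleavage of the aryl silyl ether, buffered with AcOH so that no free phenoxide attacks the neighbouring ester or the acid-sensitive alkenes.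

**Compound list**
1 | 2,6-dimethoxytoluene | COc1cccc(OC)c1C | starting material
2 | N-(2,4-dimethoxy-3-methylbenzylidene)-N-methylmethanaminium dichlorophosphate | COc1ccc(C=[N+](C)C)c(OC)c1C.[O-]P(=O)(Cl)Cl | intermediate
3 | 2,4-dimethoxy-3-methylbenzaldehyde | COc1ccc(C=O)c(OC)c1C | intermediate
4 | 2,4-dimethoxy-3-methylphenyl formate | COc1ccc(OC=O)c(OC)c1C | intermediate
5 | 2,4-dimethoxy-3-methylphenol | COc1ccc(O)c(OC)c1C | intermediate
6 | 1-(allyloxy)-2,4-dimethoxy-3-methylbenzene | C=CCOc1ccc(OC)c(C)c1OC | intermediate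
7 | 6-allyl-2,4-dimethoxy-3-methylcyclohexa-2,4-dien-1-one (racemic) | C=CCC1C=C(OC)C(C)=C(OC)C1=O | intermediate
8 | 6-allyl-2,4-dimethoxy-3-methylphenol | C=CCc1cc(OC)c(C)c(OC)c1O | intermediate
9 | (2-allyl-4,6-dimethoxy-5-methylphenoxy)(tert-butyl)dimethylsilane | C=CCc1cc(OC)c(C)c(OC)c1O[Si](C)(C)C(C)(C)C | intermediate
10 | 3-[2-(tert-butyldimethylsilyloxy)-3,5-dimethoxy-4-methylphenyl]propane-1,2-diol (racemic) | OCC(O)Cc1cc(OC)c(C)c(OC)c1O[Si](C)(C)C(C)(C)C | intermediate
11 | 2-[2-(tert-butyldimethylsilyloxy)-3,5-dimethoxy-4-methylphenyl]acetaldehyde | O=CCc1cc(OC)c(C)c(OC)c1O[Si](C)(C)C(C)(C)C | intermediate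
12 | 2-[2-(tert-butyldimethylsilyloxy)-3,5-dimethoxy-4-methylphenyl]-3-(dimethylamino)propanal (racemic) | CN(C)CC(C=O)c1cc(OC)c(C)c(OC)c1O[Si](C)(C)C(C)(C)C | intermediate
13 | 2-[2-(tert-butyldimethylsilyloxy)-3,5-dimethoxy-4-methylphenyl]prop-2-enal | C=C(C=O)c1cc(OC)c(C)c(OC)c1O[Si](C)(C)C(C)(C)C | intermediate
14 | (3S)-2-[2-(tert-butyldimethylsilyloxy)-3,5-dimethoxy-4-methylphenyl]hexa-1,5-dien-3-yl diisopinocampheylborinate | C=C(c1cc(OC)c(C)c(OC)c1O[Si](C)(C)C(C)(C)C)[C@H](CC=C)OB([C@@H]1C[C@@H]2C[C@H]([C@H]1C)C2(C)C)[C@@H]1C[C@@H]2C[C@H]([C@H]1C)C2(C)C | intermediate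
15 | (3S)-2-[2-(tert-butyldimethylsilyloxy)-3,5-dimethoxy-4-methylphenyl]hexa-1,5-dien-3-ol | C=C(c1cc(OC)c(C)c(OC)c1O[Si](C)(C)C(C)(C)C)[C@H](CC=C)O | intermediate
16 | (3S)-2-[2-(tert-butyldimethylsilyloxy)-3,5-dimethoxy-4-methylphenyl]-6-methylhepta-1,5-dien-3-ol | C=C(c1cc(OC)c(C)c(OC)c1O[Si](C)(C)C(C)(C)C)[C@H](CC=C(C)C)O | intermediate
17 | (3S)-2-[2-(tert-butyldimethylsilyloxy)-3,5-dimethoxy-4-methylphenyl]-6-methylhepta-1,5-dien-3-yl (2E)-2-methylbut-2-enoate | C=C(c1cc(OC)c(C)c(OC)c1O[Si](C)(C)C(C)(C)C)[C@H](CC=C(C)C)OC(=O)/C(C)=C/C | intermediate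
18 | (3S)-2-(2-hydroxy-3,5-dimethoxy-4-methylphenyl)-6-methylhepta-1,5-dien-3-yl (2E)-2-methylbut-2-enoate | C=C(c1cc(OC)c(C)c(OC)c1O)[C@H](CC=C(C)C)OC(=O)/C(C)=C/C | target

**Totals**
Total step count: 11. Longest linear sequence: 11 steps (1 → 18).

**Three steps most likely to fail**

Step 8 (asymmetric allylation of the polymerisation-prone 2-arylacrolein; enantiomeric excess). The fallback sets out from 13 and comes back at 15. Freshly made 13 is reduced at once (NaBH4, CeCl3·7H2O, MeOH, −40 °C) to the storable allylic alcohol 2-[2-(tert-butyldimethylsilyloxy)-3,5-dimethoxy-4-methylphenyl]prop-2-en-1-ol F1. F1 is then allylated from the alcohol oxidation level by iridium-catalysed transfer-hydrogenative coupling with allyl acetate ([Ir(cod)Cl]2, (S)-BINAP, 4-chloro-3-nitrobenzoic acid, Cs2CO3, THF, 100 °C). The aldehyde exists there only transiently and in low concentration, and 15 is formed directly. (S)-BINAP is the expected ligand enantiomer, but I am not certain of that assignment; it should be fixed against the known 1-phenylbut-3-en-1-ol benchmark and the product checked by Mosher analysis.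

Step 9 (cross-metathesis next to a free carbinol, which can bind ruthenium or trigger alkene isomerisation). The fallback sets out from 15 and comes back at 17, moving the metathesis behind the acylation. 15 is esterified first (tigloyl chloride, pyridine, DMAP, CH2Cl2) to (3S)-2-[2-(tert-butyldimethylsilyloxy)-3,5-dimethoxy-4-methylphenyl]hexa-1,5-dien-3-yl (2E)-2-methylbut-2-enoate F2. F2 is then cross-metathesised with 2-methyl-2-butene using the second-generation Hoveyda–Grubbs catalyst (H2IMes)Cl2Ru=CH(C6H4-2-OiPr) to give 17. The trisubstituted, electron-poor tiglate alkene does not take part.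

Step 11 (desilylation beside an allylic ester; risk of acyl transfer or ester loss). The fallback sets out from 16 and comes back at 18, removing silicon before the ester exists. 16 is desilylated (Bu4NF, THF, 0 °C; NH4Cl work-up) to (3S)-2-(2-hydroxy-3,5-dimethoxy-4-methylphenyl)-6-methylhepta-1,5-dien-3-ol F3. Both hydroxyls are acylated (tigloyl chloride 3 equiv, pyridine, DMAP) to give 2-[(3S)-6-methyl-3-{[(2E)-2-methylbut-2-enoyl]oxy}hepta-1,5-dien-2-yl]-3,5-dimethoxy-4-methyl... phenyl (2E)-2-methylbut-2-enoate, the bis-tiglate F4. The far more reactive aryl ester is then cleaved selectively with pyrrolidine (1.2 equiv, THF, 0 °C), leaving the secondary alkyl tiglate and giving 18.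

**Further compounds**
F1 | step 8 | 2-[2-(tert-butyldimethylsilyloxy)-3,5-dimethoxy-4-methylphenyl]prop-2-en-1-ol | C=C(CO)c1cc(OC)c(C)c(OC)c1O[Si](C)(C)C(C)(C)C
F2 | step 9 | (3S)-2-[2-(tert-butyldimethylsilyloxy)-3,5-dimethoxy-4-methylphenyl]hexa-1,5-dien-3-yl (2E)-2-methylbut-2-enoate | C=C(c1cc(OC)c(C)c(OC)c1O[Si](C)(C)C(C)(C)C)[C@H](CC=C)OC(=O)/C(C)=C/C
F3 | step 11 | (3S)-2-(2-hydroxy-3,5-dimethoxy-4-methylphenyl)-6-methylhepta-1,5-dien-3-ol | C=C(c1cc(OC)c(C)c(OC)c1O)[C@H](CC=C(C)C)O
F4 | step 11 | (3S)-2-{3,5-dimethoxy-4-methyl-2-[(2E)-2-methylbut-2-enoyloxy]phenyl}-6-methylhepta-1,5-dien-3-yl (2E)-2-methylbut-2-enoate | C=C(c1cc(OC)c(C)c(OC)c1OC(=O)/C(C)=C/C)[C@H](CC=C(C)C)OC(=O)/C(C)=C/C
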